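The runs come from a simulation on assumed constants; noise was put on by code.

16 % of the charge stands as free electrophile at 10.0 h in the theta run, and 16 % in the alpha run, whose charge is twice as large.

| setting | theta | alpha | flask |
|---|---|---|---|
| electrophile | 0.034 M (fed, over 8.0 h) | 0.075 M (fed, over 8.0 h) | 0.050 M (fed, over 8.0 h) |
| nucleophile | 0.10 M | 0.10 M | 0.100 M |
| remark | run made earlier; the fed solution adds 0.25 times the starting volume | run made earlier; the fed solution adds 0.25 times the starting volume | the fed solution adds 0.25 times the starting volume |
| time |  |  | 15 h |

| run | time / h | electrophile / % | product / % |
|---|---|---|---|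
| theta | 1.50 | 9 | 3 |
| theta | 3.00 | 13 | 5 |
| theta | 5.00 | 19 | 13 |
| theta | 6.00 | 21 | 24 |
| theta | 8.00 | 23 | 30 |
| theta | 10.0 | 16 | 42 |
| alpha | 0.667 | 8 | 0 |
| alpha | 2.00 | 12 | 6 |
| alpha | 3.00 | 16 | 5 |
| alpha | 5.00 | 21 | 15 |
| alpha | 6.00 | 20 | 19 |
| alpha | 10.0 | 16 | 35 |

(standard deviation of a reading: 2 percentage points)

- amounts are per litre of the starting volume; all of the dose is in the solution fed
- a reading or a percentage of product counts all its forms, free or not
- what has gone from electrophile into another species counts as reacted, even if it can come back
- percentages count the whole charge, also what has not yet gone in
- the earlier runs do not show how much of nucleophile is bound; that part of a forecast is a guess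
- a reading of electrophile is of its free form alone

- part of the electrophile that has reacted at 15 h
- share of the unused nucleophile that is free and not bound as protonated nucleophile, at 15 h

1. Freeze the percentage against the charge. At 5.00 h the two runs read 19 % and 21 %, a gap near the scatter of 2 percentage points. The flask's 0.050 M lies between their charges, with the same nucleophile.

2. Freeze the rate. After the feed stops at 8.0 h, free electrophile in the theta run falls from 23 % at 8.00 h to 16 % at 10.0 h. Taken as pseudo-first-order, with the nucleophile held as if constant, that fall between two readings, each with its scatter, is stretched to the flask's wait after its feed. The fade number, the natural logarithm of the factor by which free electrophile shrinks between the end of the feed and the asked time, is 1.27.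

3. From the theta reading of 23 %, carried to the flask by step 1, that number leaves 6.46 % free in the flask at 15 h. The charge less the free form gives 93.5 % reacted.

4. The number stops at the electrophile. The runs do not show bound nucleophile, so no free share of nucleophile is reckoned here.

The forecast, lower than this reckoning, gives 89 % of the electrophile reacted and 70 % of the unused nucleophile free: “The percentages barely change with loading, and alpha is only slightly slower.”

The flask gives 89.8 % of the electrophile reacted and 70.7 % of the unused nucleophile free.

    electrophile + product ⇌ idle adduct, settled at all times (K = 840 M⁻¹)
    electrophile ⇌ dormant form (K = 0.770, k = 3.15 h⁻¹)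
    electrophile + nucleophile → acid set free + product (k = 3.10 M⁻¹ h⁻¹)
    nucleophile + acid set free ⇌ protonated nucleophile, settled at all times (K = 1010 M⁻¹)

In the flask, free electrophile falls from 25.8 % at 8.00 h to 10.2 % at 15.0 h, a fade number of 0.928 against the 1.27 reckoned. In the flask at 6.71 h, the half-life of electrophile by the forward step into dormant form alone is 0.22 h, shorter than the 3.5 h for making product from electrophile and nucleophile; the rate of making product is 0.063 of that forward rate. The fade number holds no electrophile charge, so it reckons 6.46 % free for the neighbour flask charged with 0.030 M of electrophile as well, and that flask holds 9.41 % free electrophile at 15.0 h.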